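## Analysis of the target

The target 28 is the 3-hydroxy-4-methoxybenzoate of a himachalane-type diol: a cyclohexene (ring A) trans-fused to a cycloheptane (ring B), i.e. a bicyclo[5.4.0]undecene. The carbons are numbered C1 (ester-bearing CH), C2 (CH2), C3 and C4 (ring-fusion CH; C3 bonded to C11, C4 to C7), C5=C6 (C6 carries a methyl group), C7 (gem-dimethyl), C8 to C10 (CH2) and C11 (C(CH3)OH). Ring A is C1 to C6; ring B is C3, C4 and C7 to C11. The four stereocentres C1, C3, C4 and C11 are all R: the C3 and C4 hydrogens are trans, the C11 hydroxyl lies on the side of the C3 hydrogen (so the C11 methyl is axial-like), and the C1 ester oxygen also lies on that side, pseudoaxial and trans to the C3–C11 bond. Sensitive groups are the secondary allylic ester (ionisation, SN2′ attack, acyl cleavage), the tertiary alcohol (acid-induced dehydration), the free phenol and the trisubstituted alkene. The hard points are the quaternary C7 bonded to the ring-fusion centre C4 inside a seven-membered ring, the contiguous C11/C3/C4 triad, and an ester in the less accessible pseudoaxial position. The strategy rests on ring B: without C4 and C7, the carbons C3, C8, C9, C10 and C11 form a five-membered ring in which C8 and C11 both flank C3, the pattern of a 2-substituted cyclopentane-1,3-dione. Ring B is therefore such a dione that has taken up the two-carbon unit C4–C7 between C3 and C8, the signature of an enol–alkene photocycloaddition followed by retro-aldol cleavage (de Mayo reaction).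

## Retrosynthetic reasoning

**Ester bond C1–O.** 28 is unmasked from its silyl ether 27, and 27 is cut at C1–O into allylic alcohol 23 and the protected acid 26 (from 24). The cut is made with inversion (Mitsunobu) because hydride reduction of the C1 ketone should give the pseudoequatorial 1S alcohol, the epimer of what the ester needs. The coupling must invert C1 and leave the tertiary C11 alcohol alone.

**C1 carbinol and C5=C6 alkene.** 23 goes back to enone 22 by 1,2-reduction, and 22 to the saturated ketone 19 through the silyl enol ether 20 (dehydrogenation towards the methyl-bearing C6). The C6 stereocentre of 19 is given up here on purpose: it exists only to steer the ring-forming step.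

**Ring B functional groups.** 19 comes from ketal 18, 18 from hydroxy ketone 16 by deoxygenation at C8, and 16 from diketone 15 by methyl addition at C11. The two carbonyls of 15 differ in their surroundings: C8 sits next to quaternary C7, C11 next to tertiary C3, so a carbon nucleophile should choose C11. The C8 oxygen, a leftover of the ring expansion, is removed under basic conditions that ketal and tertiary alcohol tolerate.

**Key disconnection.** Bonds C3–C4 and C7–C8 are cut and C3–C8 is restored, which takes 15 back to the dione 12. This removes in one stroke the bond to the quaternary carbon (C7–C8), the ring-fusion bond (C3–C4) and both rings. What remains is a symmetric dione with an open-chain tether whose only stereocentre is C6. The forward reaction must add the enol C3=C8 of 12 across the C4=C7 alkene, fragment the cyclobutanol, and leave C3 and C4 trans.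

**Bond C2–C3.** 12 is cut between the dione carbon C3 and C2 into 10 and aldehyde 9 (reductive Knoevenagel alkylation). Direct alkylation of 10 with a neopentyl-type halide would give O-alkylation or nothing. 9 has no alpha hydrogen and so cannot enolise or epimerise.

**Bond C1–C2 and the ketal.** 9 is traced through dithioacetal 8 and ketone 7 to Weinreb amide 5 and 6. C2 enters as a formyl anion equivalent, the C1 carbonyl is masked as the ketal while C2 is still protected, and only then is the aldehyde released. The ketal protects C6 from enolisation, is transparent in the photochemical step, and survives the later basic steps.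

**Bond C5–C6.** 5 comes from imide 4, made from 1 and 2 by auxiliary-controlled enolate alkylation. This sets C6 (S), from which the absolute configuration of C4, and through it of C3, is derived.

## Alternatives that were turned down

**Alternative 1:** Only the C4–C7 bond of ring B is cut. Ring A is present from the start in a bisabolane-type monocycle A2, a silyl dienol ether (O–C1=C6–C5=C4) that carries at C3 the chain C11(CH3)(OSi)–C10–C9–C8–C7(CH3)2Cl. In the forward step a halophilic silver salt ionises the tertiary chloride and the C7 cation is captured by the gamma carbon C4, giving the bicyclic enone A1 with C5=C6 restored.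
- For: the bond to the quaternary carbon is made directly and no oxygen has to be removed from C8. A1 is the silyl ether of 22, so it would join the present endgame only a few steps from 28. On step economy after the key step this alternative is stronger.
- Against: closing a seven-membered ring with a tertiary cation competes with proton loss and hydride shifts. The nucleophile must react at C4 rather than at C6. C4 is set under kinetic control in a medium-ring transition state. The tertiary silyl ether at C11 can itself ionise under the Lewis-acidic conditions. A2 needs the C3/C11 pair (a ring CH next to an exocyclic tertiary carbinol) to be set in an open-chain setting without an obvious control element.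
- Comparison: the chosen strategy offers instead stereochemistry relayed from one easily made centre (C6) and corrected by equilibration (C3), and a precursor made by routine reactions.

**Alternative 2:** Ring A is annulated onto a preformed ring B by cutting C4–C5 and C2=C3. Eucarvone A4 supplies the C3 carbonyl, the methyl-bearing C11 and the gem-dimethyl C7, and is converted into the protected ketol A5. In the forward step the enolate of A5, which can form only towards C4, adds to 3-methylbut-3-en-2-one A6 (bond C4–C5). Aldol condensation of the methyl ketone carbon C2 with the C3 carbonyl then closes ring A as enone A3 (C2=C3).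
- For: a cheap terpene-derived ring B, classical thermal chemistry, unambiguous enolisation, no photochemistry and no C8 oxygen to delete. On cost and simplicity of operations it is stronger.
- Against: the nucleophilic carbon C4 is neopentyl and must add to a polymerisation-prone, alpha-substituted enone. The aldol closure attacks a carbonyl flanked by fully substituted C11 and branched C4. A4 is achiral, so C11 needs a separate enantioselective step or a resolution. C4 is set relative to C11 across the carbonyl with little bias. The alkene of A3 is on the wrong side, so C3 must be set by reduction and C5=C6 introduced by the same dehydrogenation as here; the endgame is no shorter.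
- Comparison: the chosen strategy offers absolute control from one auxiliary-set centre and a ring-forming step that is insensitive to crowding at C7.

**Alternative 3:** Both rings are cut in one cascade (bonds C3–C4, C1–C2 and C5=C6). The partners are the open-chain nitroalkene aldehyde A9, derived from (R)-linalool A8 (which brings C11 and C7 to C10), and the silyl enal A10. In the forward step, under a diarylprolinol silyl ether catalyst, the enamine of the C5 aldehyde attacks through C4 the nitroalkene carbon C3 (ring B). The nitronate C2 then adds to C1 of the iminium ion of A10, and the new enamine carbon C6 condenses with C5 (ring A), giving A7.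
- For: three C–C bonds, two rings and the centres C1 to C4 in one flask, C11 from the chiral pool, and catalyst control. In bonds per step and in enantiocontrol without an auxiliary it is stronger.
- Against: the first Michael step must close a seven-membered ring through an enamine whose nucleophilic carbon is neopentyl, whereas such cascades are dependable for five- and six-membered rings. The acceptor carbon C3 adjoins fully substituted C11. Intermolecular consumption of A10 can outrun the slow cyclisation. A7 carries three auxiliary groups to edit on a sensitive allylic system: nitro removed, silyl converted into the C1 hydroxyl, and the C6 formyl reduced to methyl without allylic transposition.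
- Comparison: the chosen strategy is longer but forms the seven-membered ring by ring expansion, not cyclisation, and needs fewer corrections afterwards.

Key step: step 7

Remark on the chemistry: 12 is drawn as the diketone but is taken to react as its enol; the two possible enols are identical because the dione ring is symmetric. Locants C1 to C11 in the names below are those defined in the analysis.

## Route

Step 1
Reactants: 1 (R)-4-benzyl-3-propanoyl-1,3-oxazolidin-2-one; 2 prenyl bromide (1-bromo-3-methylbut-2-ene)
Product: 4 (R)-4-benzyl-3-[(S)-2,5-dimethylhex-4-enoyl]-1,3-oxazolidin-2-one, via sodium Z-enolate 3 (not isolated)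
Conditions: NaN(SiMe3)2, THF, −78 °C; then 2, −78 to −40 °C
Reagents that add atoms: none
Why: Evans auxiliary alkylation: the chelated Z-enolate 3 is attacked by the reactive allylic bromide on the face opposite the benzyl group of the (R)-auxiliary, which should set the future C6 as S.

Step 2
Reactants: 4
Product: 5 (S)-N-methoxy-N,2,5-trimethylhex-4-enamide
Conditions: MeNHOMe·HCl, Me3Al, CH2Cl2, 0 °C to rt; aqueous potassium sodium tartrate
Reagents that add atoms: N,O-dimethylhydroxylamine hydrochloride, CNOC.Cl
Why: Weinreb transamination: the aluminium amide attacks the exocyclic carbonyl of the imide and releases the auxiliary; the reagent is not basic enough to disturb the C6 centre, and the amide allows a single addition of a carbon nucleophile.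

Step 3
Reactants: 5; 6 1,3-dithiane
Product: 7 (S)-1-(1,3-dithian-2-yl)-2,5-dimethylhex-4-en-1-one
Conditions: 6, n-BuLi, THF, −30 °C; then 5, −78 to −20 °C; aq NH4Cl
Reagents that add atoms: none
Why: Corey–Seebach formyl anion addition to a Weinreb amide: the chelated tetrahedral lithium adduct persists until the quench, so over-addition and enolisation at C6 should not occur.

Step 4
Reactants: 7
Product: 8 2-(1,3-dithian-2-yl)-2-[(S)-5-methylhex-4-en-2-yl]-1,3-dioxolane
Conditions: Me3SiOCH2CH2OSiMe3, Me3SiOTf (cat.), CH2Cl2, −78 to −20 °C; then pyridine
Reagents that add atoms: 1,2-bis(trimethylsilyloxy)ethane, C[Si](C)(C)OCCO[Si](C)(C)C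
Why: Silyl triflate-catalysed ketalization with the bis-silyl ether of the diol, driven by disiloxane formation at low temperature without water; any enolisation of 7 should go towards the sulfur-stabilised C2 side, so C6 is expected to keep its configuration.

Step 5
Reactants: 8
Product: 9 2-[(S)-5-methylhex-4-en-2-yl]-1,3-dioxolane-2-carbaldehyde
Conditions: MeI, CaCO3, MeCN/H2O (4:1), 45 °C
Reagents that add atoms: water, O
Why: S-alkylative hydrolysis of the dithioacetal: methylation creates a sulfonium leaving group and water captures the thionium ion, while CaCO3 buffers the acid so that dioxolane and alkene are untouched; the aldehyde has no alpha hydrogen.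

Step 6
Reactants: 9; 10 cyclopentane-1,3-dione
Product: 12 2-({2-[(S)-5-methylhex-4-en-2-yl]-1,3-dioxolan-2-yl}methyl)cyclopentane-1,3-dione, via alkylidene dione 11 (not isolated)
Conditions: Hantzsch ester (diethyl 2,6-dimethyl-1,4-dihydropyridine-3,5-dicarboxylate), L-proline (cat.), CH2Cl2, rt
Reagents that add atoms: none
Why: Three-component reductive Knoevenagel alkylation: amine-mediated condensation gives the strongly electrophilic alkylidene dione 11, which is reduced at once by hydride transfer from the dihydropyridine, so that clean C-monoalkylation results where direct alkylation with a neopentyl-type halide would fail.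

Step 7
Reactants: 12
Product: 15 trans-fused diketone (3R,4R,6S) carrying the C1 dioxolane, via cyclobutanol 13 (not isolated), via cis-fused C3 epimer 14 (not isolated)
Conditions: hν (254 nm, quartz), degassed MeCN (0.01 M), rt; then NaOMe (cat.), MeOH, rt
Reagents that add atoms: none
Why: Intramolecular de Mayo reaction, a known reaction type for cyclic 1,3-diones bearing an alkenyl chain at C2: the excited enol of 12 (C3=C8–OH conjugated with the C11 carbonyl) adds to the C4=C7 alkene through a 1,4-diradical. The first bond, C3–C4, closes ring A in a 6-exo, straight mode through the four-atom tether C2–C1–C6–C5, and recombination of the tertiary radicals at C7 and C8 then gives the cis-fused cyclobutanol 13. Retro-aldol cleavage of C3–C8 in this strained beta-hydroxy ketone opens the cyclobutane and expands the five-membered ring by two carbons to ring B, leaving ketones at C8 and C11; ring B is thus formed by ring expansion and not by cyclisation. C4 is controlled by the C6 methyl group, which should sit equatorial in the chair-like tether so that the new C4–C7 bond is equatorial and cis to it; the ketal carbon C1 is not stereogenic and adds no second bias. C3 arises by ketonisation of the C11 enol and is equilibrated by methoxide from 14 to the trans fusion of 15, in which C11 and C7 are both equatorial on ring A. The step needs chemoselectivity (the ketal is transparent and the tethered alkene is the only partner in reach), regioselectivity (a crossed adduct would require a seven- or eight-membered first ring) and facial selectivity at C4. A minor C4 epimer would still be a diastereomer of 15 because C6 is stereogenic, and would be removed at this stage. Photochemical bond formation is chosen because it tolerates the fully substituted C7 terminus that would defeat an enolate alkylation, and at 254 nm the strongly absorbing enol shields the weakly absorbing product ketones.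

Step 8
Reactants: 15
Product: 16 hydroxy ketone (3R,4R,6S,11R) bearing the C11 methyl carbinol plus the C8 ketone
Conditions: MeAl(OAr)2 (Ar = 2,6-di-tert-butyl-4-methylphenyl; from Me3Al and 2 ArOH), toluene, −78 °C; then MeLi, −78 °C; aqueous potassium sodium tartrate
Reagents that add atoms: methyllithium, [Li]C
Why: Amphiphilic carbonyl methylation: the bulky aluminium Lewis acid should bind the less hindered C11 carbonyl on its open equatorial side, so that MeLi attacks axially, anti to the C3 hydrogen, giving the equatorial 11R alcohol with an axial methyl group; the neopentyl C8 carbonyl is not complexed and should not react at −78 °C.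

Step 9
Reactants: 16
Product: 18 ketal alcohol (3R,4R,6S,11R) whose C8 is a methylene, via C8 hydrazone 17 (not isolated)
Conditions: N2H4·H2O, KOH, diethylene glycol, 130 °C then 200 °C
Reagents that add atoms: none
Why: Wolff–Kishner reduction (Huang-Minlon procedure): hydrazone 17 loses N2 under hot base to leave the C8 methylene; ketal and tertiary alcohol are stable to base and no stereocentre is alpha to C8.

Step 10
Reactants: 18
Product: 19 C1 ketone (3R,4R,6S,11R) with free C11 alcohol
Conditions: 1 M HCl (aq), THF, rt
Reagents that add atoms: water, O
Why: Acid-catalysed ketal hydrolysis; dilute acid at room temperature should not ionise the tertiary C11 alcohol, and the C6 methyl group stays in its equatorial position.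

Step 11
Reactants: 19
Product: 20 bis(trimethylsilyl) compound (3R,4R,11R): C1=C6 silyl enol ether plus C11 silyl ether
Conditions: Me3SiCl, NaI, Et3N, MeCN, rt to 40 °C
Reagents that add atoms: chlorotrimethylsilane, C[Si](C)(C)Cl
Why: Thermodynamic silyl enol ether formation with Me3SiI made in situ: equilibrating conditions favour the more substituted C1=C6 enol ether over the C1=C2 isomer, as with 2-methylcyclohexanone; the tertiary alcohol is silylated as well, which is harmless.

Step 12
Reactants: 20
Product: 22 enone (3R,4R,11R) with C5=C6 alkene plus free C11 alcohol, via C11 silyl ether enone 21 (not isolated)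
Conditions: Pd(OAc)2 (1.1 equiv), MeCN, rt; then 1 M HCl (aq), THF, 0 °C
Reagents that add atoms: none
Why: Saegusa–Ito oxidation: the silyl enol ether gives a palladium enolate bound at C6, beta-hydride elimination from ring carbon C5 forms the conjugated C5=C6 enone, and brief cold acid removes the labile tertiary silyl ether; the C6 stereocentre, no longer needed, disappears here.

Step 13
Reactants: 22
Product: 23 allylic alcohol (1S,3R,4R,11R)
Conditions: NaBH4, CeCl3·7H2O, MeOH, −78 to 0 °C
Reagents that add atoms: none
Why: Luche reduction: 1,2-selective hydride delivery from the axial direction, on the face of the C3 hydrogen, should give the pseudoequatorial 1S alcohol, as in the reduction of carvone to cis-carveol.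

Step 14
Reactants: 24 isovanillic acid (3-hydroxy-4-methoxybenzoic acid)
Product: 26 3-(tert-butyldimethylsilyloxy)-4-methoxybenzoic acid, via bis-silyl derivative 25 (not isolated)
Conditions: t-BuMe2SiCl, imidazole, DMF, rt; then AcOH/THF/H2O (3:1:1), rt
Reagents that add atoms: tert-butyldimethylsilyl chloride, CC(C)(C)[Si](C)(C)Cl
Why: Exhaustive silylation followed by selective hydrolysis of the far more labile silyl ester leaves the phenol masked, so that it cannot compete as a nucleophile in the next step.

Step 15
Reactants: 23; 26
Product: 27 silyl-protected ester (1R,3R,4R,11R)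
Conditions: PPh3, diisopropyl azodicarboxylate, THF, 0 °C to rt
Reagents that add atoms: none
Why: Mitsunobu esterification: the carboxylate displaces the alkoxyphosphonium group of the secondary allylic alcohol by SN2 with inversion, turning the pseudoequatorial 1S alcohol into the pseudoaxial 1R ester; the tertiary C11 alcohol cannot be activated, and SN2′ attack at C5 is hindered by the C4 and C7 substituents.

Step 16
Reactants: 27
Product: 28 target (1R,3R,4R,11R)
Conditions: Bu4NF, AcOH, THF, 0 °C
Reagents that add atoms: none
Why: Fluoride cleavage of the aryl silyl ether, buffered with acetic acid so that the phenoxide is protonated at once and neither the allylic ester nor the tertiary alcohol is affected.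

## Compound list

1 | (R)-4-benzyl-3-propanoyl-1,3-oxazolidin-2-one | CCC(=O)N1[C@H](Cc2ccccc2)COC1=O | starting material
2 | prenyl bromide (1-bromo-3-methylbut-2-ene) | CC(C)=CCBr | starting material
3 | sodium Z-enolate of 1 | C/C=C(\[O-])N1[C@H](Cc2ccccc2)COC1=O.[Na+] | intermediate
4 | (R)-4-benzyl-3-[(S)-2,5-dimethylhex-4-enoyl]-1,3-oxazolidin-2-one | O=C([C@@H](C)CC=C(C)C)N1[C@H](Cc2ccccc2)COC1=O | intermediate
5 | (S)-N-methoxy-N,2,5-trimethylhex-4-enamide | CON(C)C(=O)[C@@H](C)CC=C(C)C | intermediate
6 | 1,3-dithiane | C1CSCSC1 | starting material
7 | (S)-1-(1,3-dithian-2-yl)-2,5-dimethylhex-4-en-1-one | O=C(C1SCCCS1)[C@@H](C)CC=C(C)C | intermediate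
8 | 2-(1,3-dithian-2-yl)-2-[(S)-5-methylhex-4-en-2-yl]-1,3-dioxolane | C1(C2SCCCS2)(OCCO1)[C@@H](C)CC=C(C)C | intermediate
9 | 2-[(S)-5-methylhex-4-en-2-yl]-1,3-dioxolane-2-carbaldehyde | O=CC1(OCCO1)[C@@H](C)CC=C(C)C | intermediate
10 | cyclopentane-1,3-dione | O=C1CCC(=O)C1 | starting material
11 | 2-({2-[(S)-5-methylhex-4-en-2-yl]-1,3-dioxolan-2-yl}methylidene)cyclopentane-1,3-dione | O=C1CCC(=O)C1=CC2(OCCO2)[C@@H](C)CC=C(C)C | intermediate
12 | 2-({2-[(S)-5-methylhex-4-en-2-yl]-1,3-dioxolan-2-yl}methyl)cyclopentane-1,3-dione (C6 S; reacts as its enol) | O=C1CCC(=O)C1CC2(OCCO2)[C@@H](C)CC=C(C)C | intermediate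
13 | tricyclic cyclobutanol (3R,4S,6S,8R): cyclobutane C3–C4–C7–C8 fused cis to ring A at C3–C4 and cis to the cyclopentanone at C3–C8; C8 hydroxyl, C11 ketone, C1 dioxolane, C6 methyl, C7 gem-dimethyl | O=C1CC[C@@]2(O)C(C)(C)[C@@H]3C[C@H](C)C4(OCCO4)C[C@]123 | intermediate
14 | cis-fused diketone (3S,4R,6S), C3 epimer of 15 | C13(OCCO3)C[C@H]2[C@@H](C[C@@H]1C)C(C)(C)C(=O)CCC2=O | intermediate
15 | trans-fused diketone (3R,4R,6S): ring A with C1 spiro-dioxolane and C6 methyl; ring B with C7 gem-dimethyl and ketones at C8 and C11 | C13(OCCO3)C[C@@H]2[C@@H](C[C@@H]1C)C(C)(C)C(=O)CCC2=O | intermediate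
16 | hydroxy ketone (3R,4R,6S,11R): as 15 but C11 is C(CH3)OH, hydroxyl on the side of the C3 hydrogen; C8 ketone | C13(OCCO3)C[C@@H]2[C@@H](C[C@@H]1C)C(C)(C)C(=O)CC[C@@]2(C)O | intermediate
17 | C8 hydrazone of 16 | C13(OCCO3)C[C@@H]2[C@@H](C[C@@H]1C)C(C)(C)C(=NN)CC[C@@]2(C)O | intermediate
18 | ketal alcohol (3R,4R,6S,11R): as 16 with C8 as CH2 | C13(OCCO3)C[C@@H]2[C@@H](C[C@@H]1C)C(C)(C)CCC[C@@]2(C)O | intermediate
19 | hydroxy ketone (3R,4R,6S,11R): C1 ketone, C6 methyl, C11 tertiary alcohol | O=C1C[C@@H]2[C@@H](C[C@@H]1C)C(C)(C)CCC[C@@]2(C)O | intermediate
20 | bis(trimethylsilyl) compound (3R,4R,11R): C1=C6 trimethylsilyl enol ether and C11 trimethylsilyl ether | C1(O[Si](C)(C)C)C[C@@H]2[C@@H](CC=1C)C(C)(C)CCC[C@@]2(C)O[Si](C)(C)C | intermediate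
21 | enone (3R,4R,11R) with C11 trimethylsilyl ether | O=C1C[C@@H]2[C@@H](C=C1C)C(C)(C)CCC[C@@]2(C)O[Si](C)(C)C | intermediate
22 | enone (3R,4R,11R): C1 ketone, C5=C6 alkene with C6 methyl, C11 tertiary alcohol | O=C1C[C@@H]2[C@@H](C=C1C)C(C)(C)CCC[C@@]2(C)O | intermediate
23 | allylic alcohol (1S,3R,4R,11R): C1 hydroxyl trans to the C3 hydrogen | O[C@H]1C[C@@H]2[C@@H](C=C1C)C(C)(C)CCC[C@@]2(C)O | intermediate
24 | isovanillic acid (3-hydroxy-4-methoxybenzoic acid) | COc1ccc(C(=O)O)cc1O | starting material
25 | tert-butyldimethylsilyl 3-(tert-butyldimethylsilyloxy)-4-methoxybenzoate | COc1ccc(C(=O)O[Si](C)(C)C(C)(C)C)cc1O[Si](C)(C)C(C)(C)C | intermediate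
26 | 3-(tert-butyldimethylsilyloxy)-4-methoxybenzoic acid | COc1ccc(C(=O)O)cc1O[Si](C)(C)C(C)(C)C | intermediate
27 | (1R,3R,4R,11R) C1 ester of the diol with 26 (phenol as tert-butyldimethylsilyl ether) | COc1ccc(C(=O)O[C@@H]2C[C@@H]3[C@@H](C=C2C)C(C)(C)CCC[C@@]3(C)O)cc1O[Si](C)(C)C(C)(C)C | intermediate
28 | target, (1R,3R,4R,11R); systematic: (2R,4aR,9R,9aR)-9-hydroxy-3,5,5,9-tetramethyl-2,4a,5,6,7,8,9,9a-octahydro-1H-benzo[7]annulen-2-yl 3-hydroxy-4-methoxybenzoate | COc1ccc(C(=O)O[C@@H]2C[C@@H]3[C@@H](C=C2C)C(C)(C)CCC[C@@]3(C)O)cc1O | target

## Step count and least certain steps

Total: 16 steps. Longest linear sequence: 15 steps (steps 1 to 13, 15 and 16); step 14 is a one-step branch. Enantiopurity rests on the auxiliary-set C6 centre and on removing any C4-epimeric diastereomer at the stage of 15, before C6 is destroyed in step 12.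

**Step 7 (key step).** The 1,4-diradical may revert or transfer hydrogen (disproportionation to an isopropenyl-substituted monocycle) instead of closing the congested C7–C8 bond. The free enol may be excited inefficiently because of aggregation. The product ketones may undergo secondary alpha-cleavage next to C7 on over-irradiation. Facial selectivity at C4 may be incomplete. Fallback: 12 would be O-acetylated (acetic anhydride, pyridine, 4-dimethylaminopyridine) to the enol acetate F1. Its enone chromophore can be irradiated through Pyrex above 300 nm, if needed with a triplet sensitiser, and the photoadduct is no longer a free beta-hydroxy ketone. The acetoxy cyclobutane F2 would be isolated and then treated with K2CO3 in methanol, which removes the acetate, triggers the retro-aldol ring expansion and equilibrates C3, returning to the route at 15.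

**Step 8.** Facial selectivity of methyl delivery may be poor or reversed, because the seven-membered ring is flexible and the bulky aluminium reagent may not complex one side selectively. Attack at C8 is a lesser risk. Fallback: from 15, dimethylsulfonium methylide (Me3SI, n-BuLi, THF) would transfer CH2 to C11. This small ylide is known to attack cyclic ketones axially, giving the spiro-epoxide F3 with an equatorial oxygen. LiAlH4 would then open the epoxide at its CH2 terminus (forming the same C11 carbinol) and reduce the C8 ketone, giving the diol F4. Selective oxidation of the secondary alcohol (Dess–Martin periodinane) returns to 16.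

**Step 9.** Hydrazone formation may fail at the neopentyl C8 carbonyl, which may also be masked as a transannular hemiketal with the C11 hydroxyl, and long heating in strong base may degrade the material. Fallback: 16 would be reduced with NaBH4 to the diol F4. Its secondary hydroxyl would be converted with 1,1′-thiocarbonyldiimidazole into the imidazolyl thiocarbonate F5 (the tertiary alcohol does not react). Barton–McCombie deoxygenation (Bu3SnH, azobisisobutyronitrile, toluene, reflux) returns to 18.

**Step 4.** Ketalization may be slow at a carbonyl flanked by the dithiane and the branched C6, and forcing it with acid may erode the C6 centre through enol or enol ether intermediates. Fallback: from 5, addition of [(4-methoxybenzyl)oxy]methyllithium (from the corresponding tributylstannane and n-BuLi) would give the ketone F6, whose carbonyl has an unbranched neighbour. The same silyl triflate ketalization would give F7, oxidative removal of the 4-methoxybenzyl group (2,3-dichloro-5,6-dicyano-1,4-benzoquinone, buffered CH2Cl2/H2O) the alcohol F8, and Swern oxidation returns to 9.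

**Step 15.** The activated allylic alcohol may ionise or eliminate (diene formation, SN2′ substitution, loss of stereochemical fidelity), because displacement at a hindered secondary allylic centre by a weakly acidic benzoic acid is slow. Fallback: from 22, Corey–Bakshi–Shibata reduction with the (S)-configured methyl oxazaborolidine and BH3·SMe2 would be used. Its usual sense of induction, with the alkenyl side as the large group, corresponds to 1R, so it should give the 1R allylic alcohol F9 directly under reagent control. Acylation of F9 with 26 (carbodiimide, 4-dimethylaminopyridine) proceeds with retention and returns to 27.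

## Further compounds

F1 | step 7 | enol acetate of 12: 3-oxo-2-({2-[(S)-5-methylhex-4-en-2-yl]-1,3-dioxolan-2-yl}methyl)cyclopent-1-en-1-yl acetate | CC(=O)OC1=C(CC2(OCCO2)[C@@H](C)CC=C(C)C)C(=O)CC1
F2 | step 7 | acetoxy cyclobutane photoadduct (acetate of 13, same configuration) | O=C1CC[C@@]2(OC(C)=O)C(C)(C)[C@@H]3C[C@H](C)C4(OCCO4)C[C@]123
F3 | step 8 | C11 spiro-epoxide of 15 (oxygen on the side of the C3 hydrogen, CH2 axial), C8 ketone | C13(OCCO3)C[C@@H]2[C@@H](C[C@@H]1C)C(C)(C)C(=O)CC[C@@]24OC4
F4 | step 8 | diol: 16 with the C8 ketone reduced to a secondary alcohol (C8 configuration not controlled) | C13(OCCO3)C[C@@H]2[C@@H](C[C@@H]1C)C(C)(C)C(O)CC[C@@]2(C)O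
F5 | step 9 | C8 O-(imidazol-1-ylthiocarbonyl) derivative of F4 | C13(OCCO3)C[C@@H]2[C@@H](C[C@@H]1C)C(C)(C)C(OC(=S)n4ccnc4)CC[C@@]2(C)O
F6 | step 4 | (S)-1-[(4-methoxybenzyl)oxy]-3,6-dimethylhept-5-en-2-one | COc1ccc(COCC(=O)[C@@H](C)CC=C(C)C)cc1
F7 | step 4 | 2-{[(4-methoxybenzyl)oxy]methyl}-2-[(S)-5-methylhex-4-en-2-yl]-1,3-dioxolane | COc1ccc(COCC2(OCCO2)[C@@H](C)CC=C(C)C)cc1
F8 | step 4 | {2-[(S)-5-methylhex-4-en-2-yl]-1,3-dioxolan-2-yl}methanol | OCC1(OCCO1)[C@@H](C)CC=C(C)C
F9 | step 15 | allylic alcohol (1R,3R,4R,11R), C1 epimer of 23 | O[C@@H]1C[C@@H]2[C@@H](C=C1C)C(C)(C)CCC[C@@]2(C)O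
A1 | alternative 1 | bicyclic C1 enone with C5=C6 alkene and C11 tert-butyldimethylsilyl ether | O=C1C[C@@H]2[C@@H](C=C1C)C(C)(C)CCC[C@@]2(C)O[Si](C)(C)C(C)(C)C
A2 | alternative 1 | monocyclic trimethylsilyl dienol ether (C1=C6, C4=C5) carrying at C3 the (R)-6-chloro-6-methyl-2-(tert-butyldimethylsilyloxy)heptan-2-yl chain | C1(O[Si](C)(C)C)C[C@H](C=CC=1C)[C@](C)(O[Si](C)(C)C(C)(C)C)CCCC(C)(C)Cl
A3 | alternative 2 | bicyclic C1 enone with C2=C3 alkene, C6 methyl and C11 methoxymethyl ether | O=C1C=C2[C@@H](C[C@@H]1C)C(C)(C)CCC[C@@]2(C)OCOC
A4 | alternative 2 | eucarvone (2,6,6-trimethylcyclohepta-2,4-dien-1-one) | CC1=CC=CC(C)(C)CC1=O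
A5 | alternative 2 | (R)-2-(methoxymethoxy)-2,6,6-trimethylcycloheptan-1-one | O=C1CC(C)(C)CCC[C@@]1(C)OCOC
A6 | alternative 2 | 3-methylbut-3-en-2-one | CC(=C)C(C)=O
A7 | alternative 3 | bicyclic enal with C1 dimethyl(phenyl)silyl, C2 nitro, C6 formyl and C11 triethylsilyl ether | C[Si](C)(c1ccccc1)[C@@H]1[C@H]([N+](=O)[O-])[C@@H]2[C@@H](C=C1C=O)C(C)(C)CCC[C@@]2(C)O[Si](CC)(CC)CC
A8 | alternative 3 | (R)-linalool | C=C[C@](C)(O)CCC=C(C)C
A9 | alternative 3 | (R,E)-3,3,7-trimethyl-9-nitro-7-(triethylsilyloxy)non-8-enal | O=CCC(C)(C)CCC[C@@](C)(O[Si](CC)(CC)CC)/C=C/[N+](=O)[O-]
A10 | alternative 3 | (E)-3-[dimethyl(phenyl)silyl]prop-2-enal | C[Si](C)(c1ccccc1)/C=C/C=O
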